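**Retrosynthetic overview**

1. Numbering: C1 is the lactone carbonyl, then round the ring to C13 (the ethyl-bearing carbinol) and the ring oxygen; C4′ is the hydroxymethyl carbon. The strategy rests on the C6(OMe)=C7 enol ether inside the 14-membered lactone ring: ring atoms C5 and C8 are cis across it, which is what a syn addition to a C6≡C7 ring alkyne delivers, and the C10(=CH2)–C11=C12 diene does not react with alkylidynes.
2. Target ⇐ C3 carbinol oxidation and desilylation ⇐ C6 methyl enol ether ⇐ C6 alkenyl iodide ⇐ oxasilolane from a C4–O–SiMe2H tether (syn-hydrosilylation, Si to C6) ⇐ 14-membered cycloalkyne ⇐ ring-closing alkyne metathesis joining C6 and C7 of a seco ester with two methyl-capped alkynes.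
3. Seco ester ⇐ Yamaguchi ester of a C1–C6 acid and a C7–C13 dienyl alcohol. Acid: C4 by Sharpless epoxidation of mono-silylated 2-methylenepropane-1,3-diol (the free diol would give an achiral epoxide), propynyl opening, C2 by Evans aldol. Alcohol: C8 by Evans alkylation with 2,3-dibromopropene, C13 by lipase resolution, C10–C11 by Suzuki coupling.
4. C3 is kept as a TES-protected carbinol from the aldol to the last step but one. An α-methyl β-keto ester is acidic enough to exchange with the silanolate ligands on molybdenum, would be C-vinylated by copper next to the C6 iodide, and would leave C2 unfixed. The C4 hydroxyl is re-silylated before the copper step because a free γ-hydroxy alkenyl iodide can close to an oxetane.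
5. Ring order: the macrocycle is the only ring of the target and closes in step 19; a five-membered oxasilolane forms in step 21 and is opened again in step 22.

Key step: step 19

Remark: once C3 is a ketone, C2 is an epimerisable β-keto ester centre; it is set as 2R by auxiliary control in step 15 and is assumed to hold under the buffered conditions of steps 26 and 27.

**Route**

Step 1
Reactants: 1 2-methylenepropane-1,3-diol
Product: 2 2-[(triisopropylsilyloxy)methyl]prop-2-en-1-ol
Conditions: NaH (1.0 equiv), THF, 0 °C → rt; i-Pr3SiCl (1.0 equiv)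
Reagents that add atoms: chlorotriisopropylsilane, CC(C)[Si](Cl)(C(C)C)C(C)C
Why: Silylation of the monosodium alkoxide of a symmetrical diol (Williamson-type O-silylation) should stop at the mono-ether, which breaks the symmetry that would otherwise make the epoxide achiral.

Step 2
Reactants: 2 2-[(triisopropylsilyloxy)methyl]prop-2-en-1-ol
Product: 3 (R)-{2-[(triisopropylsilyloxy)methyl]oxiran-2-yl}methanol
Conditions: Ti(OiPr)4 (10 mol%), D-(−)-diisopropyl tartrate (12 mol%), t-BuOOH, 4 Å molecular sieves, CH2Cl2, −20 °C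
Reagents that add atoms: tert-butyl hydroperoxide, CC(C)(C)OO
Why: Katsuki–Sharpless asymmetric epoxidation of a 2-substituted allylic alcohol: the titanium/D-(−)-tartrate complex should deliver oxygen to the alkene face that gives the (R)-epoxide, which sets C4.

Step 3
Reactants: 3 (R)-{2-[(triisopropylsilyloxy)methyl]oxiran-2-yl}methanol
Product: 4 (S)-triethyl({2-[(triisopropylsilyloxy)methyl]oxiran-2-yl}methoxy)silane
Conditions: Et3SiCl, imidazole, CH2Cl2, 0 °C
Reagents that add atoms: chlorotriethylsilane, CC[Si](Cl)(CC)CC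
Why: Imidazole-promoted O-silylation caps the primary hydroxyl as the TES ether, so that step 4 generates no primary alkoxide next to a silyl ether and C4 cannot be scrambled by silyl migration between the two CH2O arms.

Step 4
Reactants: 4 (S)-triethyl({2-[(triisopropylsilyloxy)methyl]oxiran-2-yl}methoxy)silane; 5 1-propynyllithium
Product: 6 (S)-2-[(triethylsilyloxy)methyl]-1-(triisopropylsilyloxy)hex-4-yn-2-ol
Conditions: 5 (3 equiv), BF3·OEt2 (promoter, 3 equiv), THF, −78 °C; NH4Cl (aq) at −78 °C
Reagents that add atoms: none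
Why: Yamaguchi–Hirao alkynylation: the BF3-activated 2,2-disubstituted epoxide is opened in SN2 fashion at its unhindered CH2 terminus by the alkynyllithium, forming C5–C6 without touching the C4 stereocentre.

Step 5
Reactants: 6 (S)-2-[(triethylsilyloxy)methyl]-1-(triisopropylsilyloxy)hex-4-yn-2-ol
Product: 7 (S)-2-[(triethylsilyloxy)methyl]-1-(triisopropylsilyloxy)-2-(trimethylsilyloxy)hex-4-yne
Conditions: Me3SiOTf, 2,6-lutidine, CH2Cl2, −78 °C
Reagents that add atoms: trimethylsilyl triflate, C[Si](C)(C)OS(=O)(=O)C(F)(F)F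
Why: Silyl triflate silylation of the hindered tertiary alcohol installs the trimethylsilyl ether, the one silyl group that can later be removed selectively to free the C4 oxygen for the tether.

Step 6
Reactants: 7 (S)-2-[(triethylsilyloxy)methyl]-1-(triisopropylsilyloxy)-2-(trimethylsilyloxy)hex-4-yne
Product: 8 (R)-2-[(triisopropylsilyloxy)methyl]-2-(trimethylsilyloxy)hex-4-ynal
Conditions: (COCl)2, DMSO, CH2Cl2, −78 → −30 °C; Et3N, −78 → 0 °C
Reagents that add atoms: none
Why: Swern oxidation of a primary triethylsilyl ether: the chlorosulfonium reagent desilylates and oxidises the unhindered primary TES ether directly to the aldehyde, while the tertiary TMS and the bulky TIPS ethers should not react.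

Step 7
Reactants: 9 (R)-4-benzyl-3-propionyloxazolidin-2-one; 10 2,3-dibromopropene
Product: 12 (R)-4-benzyl-3-[(S)-4-bromo-2-methylpent-4-enoyl]oxazolidin-2-one, via sodium enolate 11 (not isolated)
Conditions: NaN(SiMe3)2, THF, −78 °C; 10 (3 equiv), −78 → −40 °C
Reagents that add atoms: none
Why: Evans asymmetric alkylation: the chelated sodium Z-enolate is alkylated by the allylic bromide on the face away from the benzyl group, which sets C8 as S.

Step 8
Reactants: 12 (R)-4-benzyl-3-[(S)-4-bromo-2-methylpent-4-enoyl]oxazolidin-2-one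
Product: 13 (S)-4-bromo-2-methylpent-4-en-1-ol
Conditions: LiBH4, MeOH (1 equiv), Et2O, 0 °C
Reagents that add atoms: none
Why: Reductive cleavage of the N-acyl oxazolidinone by borohydride attack at the exocyclic carbonyl gives the primary alcohol and returns the auxiliary, leaving the alkenyl bromide and C8 untouched.

Step 9
Reactants: 13 (S)-4-bromo-2-methylpent-4-en-1-ol
Product: 14 (S)-4-bromo-2-methylpent-4-enal
Conditions: Dess–Martin periodinane, NaHCO3, CH2Cl2, 0 °C → rt; used crude
Reagents that add atoms: none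
Why: Dess–Martin oxidation under bicarbonate buffer gives the α-branched aldehyde without epimerisation at C8.

Step 10
Reactants: 14 (S)-4-bromo-2-methylpent-4-enal
Product: 15 (S)-2-bromo-4-methylhex-1-en-5-yne
Conditions: dimethyl (1-diazo-2-oxopropyl)phosphonate, K2CO3, MeOH, 0 °C → rt
Reagents that add atoms: dimethyl (1-diazo-2-oxopropyl)phosphonate, CC(=O)C(=[N+]=[N-])P(=O)(OC)OC
Why: Seyferth–Gilbert homologation with the Ohira–Bestmann reagent converts the aldehyde carbon (C7) into a terminal alkyne under mild carbonate conditions that should not epimerise C8.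

Step 11
Reactants: 15 (S)-2-bromo-4-methylhex-1-en-5-yne
Product: 17 (S)-2-bromo-4-methylhept-1-en-5-yne, via lithium acetylide 16 (not isolated)
Conditions: LiN(iPr)2, THF, −78 °C; MeI, −78 °C → rt
Reagents that add atoms: iodomethane, CI
Why: Alkyne deprotonation with a lithium amide (which, unlike an alkyllithium, does not exchange the alkenyl bromide) followed by SN2 methylation gives the methyl-capped alkyne required for metathesis.

Step 12
Reactants: 18 pent-1-yn-3-ol (racemic)
Product: 20 rac-(Z)-1-iodo-2-methylpent-1-en-3-ol, via alkenylmagnesium alkoxide 19 (not isolated)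
Conditions: MeMgBr (2.5 equiv), CuI (10 mol%), THF, −10 °C → rt; I2, −78 → 0 °C
Reagents that add atoms: methylmagnesium bromide, C[Mg]Br; iodine, II
Why: Copper-catalysed carbomagnesiation of a propargylic alkoxide: anti addition through the five-membered magnesium chelate places methyl on C12 and magnesium on C11 cis to the carbinol carbon, and iodinolysis with retention gives the Z-iodide.

Step 13
Reactants: 20 rac-(Z)-1-iodo-2-methylpent-1-en-3-ol
Product: 21 (S,Z)-1-iodo-2-methylpent-1-en-3-ol
Conditions: Candida antarctica lipase B (immobilised), vinyl acetate, t-BuOMe, 30 °C, stopped just past half conversion; chromatography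
Reagents that add atoms: none
Why: Lipase-catalysed acylative kinetic resolution: by the Kazlauskas rule the enzyme should acetylate the R alcohol (alkenyl as large, ethyl as medium group) and leave the S alcohol, which fixes C13.

Step 14
Reactants: 17 (S)-2-bromo-4-methylhept-1-en-5-yne; 21 (S,Z)-1-iodo-2-methylpent-1-en-3-ol
Product: 24 (3S,4Z,8S)-4,8-dimethyl-6-methylideneundec-4-en-9-yn-3-ol, via alkenyllithium 22 (not isolated), via lithium alkenyltriisopropoxyborate 23 (not isolated)
Conditions: 17, t-BuLi (2.0 equiv), Et2O, −78 °C; B(OiPr)3, −78 °C → rt; then 21, Pd(PPh3)4 (5 mol%), K3PO4 (aq), THF, 50 °C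
Reagents that add atoms: none
Why: Bromine–lithium exchange, trapping as the borate and Suzuki–Miyaura coupling with the alkenyl iodide form C10–C11 with retention of the Z geometry and tolerate the free hydroxyl.

Step 15
Reactants: 9 (R)-4-benzyl-3-propionyloxazolidin-2-one; 8 (R)-2-[(triisopropylsilyloxy)methyl]-2-(trimethylsilyloxy)hex-4-ynal
Product: 26 (R)-4-benzyl-3-{(2R,3R,4R)-3-hydroxy-2-methyl-4-[(triisopropylsilyloxy)methyl]-4-(trimethylsilyloxy)oct-6-ynoyl}oxazolidin-2-one, via boron enolate 25 (not isolated)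
Conditions: 9, Bu2BOTf, Et3N, CH2Cl2, −78 → 0 °C; 8, −78 → 0 °C; pH 7 buffer, MeOH, H2O2, 0 °C
Reagents that add atoms: none
Why: Evans syn-aldol reaction: the dibutylboron Z-enolate adds through a Zimmerman–Traxler chair under control of the auxiliary, which sets C2 as R and gives the 2,3-syn carbinol (3R) whose configuration is erased later by oxidation.

Step 16
Reactants: 26 aldol adduct
Product: 27 (R)-4-benzyl-3-{(2R,3R,4R)-2-methyl-3-(triethylsilyloxy)-4-[(triisopropylsilyloxy)methyl]-4-(trimethylsilyloxy)oct-6-ynoyl}oxazolidin-2-one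
Conditions: Et3SiOTf, 2,6-lutidine, CH2Cl2, −78 → 0 °C
Reagents that add atoms: triethylsilyl triflate, CC[Si](CC)(CC)OS(=O)(=O)C(F)(F)F
Why: Silyl triflate silylation of the hindered secondary alcohol masks C3 as a TES ether, so that the later metal-mediated steps never meet an acidic β-keto ester and C2 stays fixed.

Step 17
Reactants: 27 TES-protected imide
Product: 28 (2R,3R,4R)-2-methyl-3-(triethylsilyloxy)-4-[(triisopropylsilyloxy)methyl]-4-(trimethylsilyloxy)oct-6-ynoic acid
Conditions: LiOH, H2O2, THF/H2O (3:1), 0 °C; Na2SO3; NaHSO4 (aq) to pH 4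
Reagents that add atoms: hydrogen peroxide (as LiOOH), OO
Why: Evans hydrolysis with lithium hydroperoxide cleaves the imide at the exocyclic carbonyl without epimerising C2, and the cold, briefly basic medium should leave the silyl ethers in place.

Step 18
Reactants: 28 C1–C6 acid; 24 (3S,4Z,8S)-4,8-dimethyl-6-methylideneundec-4-en-9-yn-3-ol
Product: 30 (3S,4Z,8S)-4,8-dimethyl-6-methylideneundec-4-en-9-yn-3-yl (2R,3R,4R)-2-methyl-3-(triethylsilyloxy)-4-[(triisopropylsilyloxy)methyl]-4-(trimethylsilyloxy)oct-6-ynoate, via mixed anhydride 29 (not isolated)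
Conditions: 2,4,6-trichlorobenzoyl chloride, Et3N, toluene, rt; then 24, DMAP, toluene, rt
Reagents that add atoms: none
Why: Yamaguchi esterification: the mixed 2,4,6-trichlorobenzoic anhydride is opened by DMAP and the acylpyridinium acylates the hindered allylic alcohol without touching C2 or C13.

Step 19
Reactants: 30 seco ester bis(methylalkyne)
Product: 31 14-membered cycloalkyne lactone (C6≡C7; C3 OSiEt3; C4 OSiMe3; C4′ OSi(iPr)3; 11Z; 2R,3R,4R,8S,13S)
Conditions: Mo(≡CC6H4OMe-4)(OSiPh3)3 (15 mol%), powdered 5 Å molecular sieves, toluene (0.002 M), rt → 50 °C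
Reagents that add atoms: none
Why: The alkylidyne adds one methylalkyne in a [2+2] cycloaddition to a metallacyclobutadiene, cycloreverts to a substrate-bound alkylidyne with loss of but-2-yne, and repeats the sequence intramolecularly with the second alkyne to release the cycloalkyne and regenerate the catalyst. The closest known reaction type is ring-closing alkyne metathesis of methyl-capped diynes to cycloalkynes of twelve or more ring atoms with molybdenum alkylidyne silanolate catalysts. The 14-membered ring closes by direct union of C6 and C7, both of which become ring atoms, and no stereocentre is formed. The step needs ring closure to beat oligomerisation, which high dilution and trapping of but-2-yne in the molecular sieves should secure, and it needs chemoselectivity for the two alkynes, which is given because alkylidynes do not engage the diene, the ester or the silyl ethers. C3 is carried as a silylated carbinol so that no acidic α-methyl β-keto ester is present to exchange with the silanolate ligands.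

Step 20
Reactants: 31 cycloalkyne lactone
Product: 32 cycloalkyne lactone with free C4 hydroxyl (C3 OSiEt3; C4′ OSi(iPr)3)
Conditions: pyridinium p-toluenesulfonate (0.1 equiv), MeOH/CH2Cl2, 0 °C
Reagents that add atoms: none
Why: Acid-catalysed methanolysis of the trimethylsilyl ether, by far the most labile of the three silyl groups, should free the C4 hydroxyl while the hindered secondary TES and the primary TIPS ethers stay.

Step 21
Reactants: 32 C4-hydroxy cycloalkyne
Product: 34 oxasilolane-fused macrocycle (SiMe2 bridging O4 and C6; C6=C7 with C5 and C8 cis; H on C7), via dimethylsilyl ether 33 (not isolated)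
Conditions: Me2SiHCl, Et3N, DMAP (cat.), CH2Cl2, 0 °C → rt; filtration, solvent exchange; H2PtCl6·6H2O (0.5 mol%), THF, rt → 50 °C
Reagents that add atoms: chlorodimethylsilane, C[SiH](C)Cl
Why: O-silylation followed by platinum-catalysed intramolecular syn-hydrosilylation (5-exo-dig) delivers silicon to C6 and hydrogen to C7 from the same side, so the tether fixes the regiochemistry and the syn addition fixes C5 and C8 cis; the endo mode would need a trans double bond in a six-membered ring.

Step 22
Reactants: 34 oxasilolane-fused macrocycle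
Product: 35 C6 alkenyl iodide (C5 and C8 cis; free C4 hydroxyl; C3 OSiEt3; C4′ OSi(iPr)3)
Conditions: N-iodosuccinimide (1.2 equiv), 2,6-lutidine, (CF3)2CHOH/CH2Cl2, −20 → 0 °C, dark; Na2S2O3 (aq); citric acid (aq)/THF, 0 °C
Reagents that add atoms: N-iodosuccinimide, O=C1CCC(=O)N1I
Why: Iododesilylation: iodonium attacks the silicon-bearing C6 (ipso), the β-silyl cation collapses with loss of silicon and retention of geometry, and hydrolysis of the remaining Si–O bond returns the C4 hydroxyl.

Step 23
Reactants: 35 C6 alkenyl iodide with free C4 hydroxyl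
Product: 36 C6 alkenyl iodide with C3 and C4 OSiEt3 and C4′ OSi(iPr)3
Conditions: Et3SiOTf, 2,6-lutidine, CH2Cl2, −78 → 0 °C
Reagents that add atoms: triethylsilyl triflate, CC[Si](CC)(CC)OS(=O)(=O)C(F)(F)F
Why: Silyl triflate silylation of the tertiary C4 hydroxyl removes the γ-hydroxy alkenyl iodide motif, which under copper catalysis could close to a 2-alkylidene oxetane by 4-exo O-vinylation.

Step 24
Reactants: 36 fully silylated C6 alkenyl iodide
Product: 37 C6 methyl enol ether (C5 and C8 cis; C3 and C4 OSiEt3; C4′ OSi(iPr)3)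
Conditions: CuI (20 mol%), 3,4,7,8-tetramethyl-1,10-phenanthroline (40 mol%), Cs2CO3 (2 equiv), MeOH (10 equiv), toluene, 80 °C, sealed tube; Et3N-deactivated silica
Reagents that add atoms: methanol, CO
Why: Ullmann-type copper-catalysed C–O coupling of an alkenyl iodide with an alcohol is stereoretentive and should replace iodine by methoxy at C6 with C5 and C8 still cis.

Step 25
Reactants: 37 C6 methyl enol ether
Product: 38 C3 carbinol (C4 OSiEt3; C4′ OSi(iPr)3; enol ether intact)
Conditions: Bu4NF/AcOH (1:1), THF, 0 °C; Et3N-deactivated silica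
Reagents that add atoms: none
Why: Buffered fluoride desilylation should remove the secondary TES ether first (the tertiary TES ether is more hindered, the TIPS ether far less fluoride-labile), the near-neutral medium spares the enol ether, and loss of the C4 TES group as well would be harmless because a tertiary alcohol is not oxidised in step 26.

Step 26
Reactants: 38 C3 carbinol
Product: 39 C3 ketone (C4 OSiEt3; C4′ OSi(iPr)3)
Conditions: Dess–Martin periodinane, NaHCO3, CH2Cl2, 0 °C → rt
Reagents that add atoms: none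
Why: Dess–Martin oxidation under bicarbonate buffer converts the C3 carbinol into the ketone without the acid that would hydrolyse the enol ether or the base that would epimerise C2, which is now α to two carbonyls.

Step 27
Reactants: 39 C3 ketone
Product: 40 CNP0325854.3 (target)
Conditions: Bu4NF/AcOH (1:1), THF, 0 °C → rt; Et3N-deactivated silica
Reagents that add atoms: none
Why: Buffered fluoride desilylation frees the C4 and C4′ hydroxyls under near-neutral conditions, avoiding enol ether hydrolysis, C2 epimerisation and attack of a C4 alkoxide on the lactone carbonyl.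

**Compound list**

1 | 2-methylenepropane-1,3-diol | C=C(CO)CO | starting material
2 | 2-[(triisopropylsilyloxy)methyl]prop-2-en-1-ol | C=C(CO)CO[Si](C(C)C)(C(C)C)C(C)C | intermediate
3 | (R)-{2-[(triisopropylsilyloxy)methyl]oxiran-2-yl}methanol | OC[C@]1(CO[Si](C(C)C)(C(C)C)C(C)C)CO1 | intermediate
4 | (S)-triethyl({2-[(triisopropylsilyloxy)methyl]oxiran-2-yl}methoxy)silane | CC[Si](CC)(CC)OC[C@]1(CO[Si](C(C)C)(C(C)C)C(C)C)CO1 | intermediate
5 | 1-propynyllithium | [Li]C#CC | starting material
6 | (S)-2-[(triethylsilyloxy)methyl]-1-(triisopropylsilyloxy)hex-4-yn-2-ol | CC[Si](CC)(CC)OC[C@](O)(CO[Si](C(C)C)(C(C)C)C(C)C)CC#CC | intermediate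
7 | (S)-2-[(triethylsilyloxy)methyl]-1-(triisopropylsilyloxy)-2-(trimethylsilyloxy)hex-4-yne | CC[Si](CC)(CC)OC[C@](O[Si](C)(C)C)(CO[Si](C(C)C)(C(C)C)C(C)C)CC#CC | intermediate
8 | (R)-2-[(triisopropylsilyloxy)methyl]-2-(trimethylsilyloxy)hex-4-ynal | O=C[C@](O[Si](C)(C)C)(CO[Si](C(C)C)(C(C)C)C(C)C)CC#CC | intermediate
9 | (R)-4-benzyl-3-propionyloxazolidin-2-one | CCC(=O)N1C(=O)OC[C@H]1Cc1ccccc1 | starting material
10 | 2,3-dibromopropene | C=C(Br)CBr | starting material
11 | sodium (Z)-enolate of 9 | C/C=C(\O[Na])N1C(=O)OC[C@H]1Cc1ccccc1 | intermediate (not isolated)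
12 | (R)-4-benzyl-3-[(S)-4-bromo-2-methylpent-4-enoyl]oxazolidin-2-one | O=C([C@@H](C)CC(Br)=C)N1C(=O)OC[C@H]1Cc1ccccc1 | intermediate
13 | (S)-4-bromo-2-methylpent-4-en-1-ol | OC[C@@H](C)CC(Br)=C | intermediate
14 | (S)-4-bromo-2-methylpent-4-enal | O=C[C@@H](C)CC(Br)=C | intermediate
15 | (S)-2-bromo-4-methylhex-1-en-5-yne | C#C[C@@H](C)CC(Br)=C | intermediate
16 | lithium acetylide of 15 | [Li]C#C[C@@H](C)CC(Br)=C | intermediate (not isolated)
17 | (S)-2-bromo-4-methylhept-1-en-5-yne | CC#C[C@@H](C)CC(Br)=C | intermediate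
18 | pent-1-yn-3-ol (racemic) | C#CC(O)CC | starting material
19 | rac-(Z)-alkenylmagnesium bromide alkoxide (Mg on C11 cis to the carbinol carbon) | Br[Mg]/C=C(/C)C(CC)O[Mg]Br | intermediate (not isolated)
20 | rac-(Z)-1-iodo-2-methylpent-1-en-3-ol | I/C=C(/C)C(CC)O | intermediate
21 | (S,Z)-1-iodo-2-methylpent-1-en-3-ol | I/C=C(/C)[C@H](CC)O | intermediate
22 | (S)-(4-methylhept-1-en-5-yn-2-yl)lithium | CC#C[C@@H](C)CC([Li])=C | intermediate (not isolated)
23 | lithium triisopropoxy[(S)-4-methylhept-1-en-5-yn-2-yl]borate | CC#C[C@@H](C)CC(=C)[B-](OC(C)C)(OC(C)C)OC(C)C.[Li+] | intermediate (not isolated)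
24 | (3S,4Z,8S)-4,8-dimethyl-6-methylideneundec-4-en-9-yn-3-ol | CC#C[C@@H](C)CC(=C)/C=C(/C)[C@H](CC)O | intermediate
25 | dibutylboron (Z)-enolate of 9 | C/C=C(\OB(CCCC)CCCC)N1C(=O)OC[C@H]1Cc1ccccc1 | intermediate (not isolated)
26 | (R)-4-benzyl-3-{(2R,3R,4R)-3-hydroxy-2-methyl-4-[(triisopropylsilyloxy)methyl]-4-(trimethylsilyloxy)oct-6-ynoyl}oxazolidin-2-one | O=C(N1C(=O)OC[C@H]1Cc1ccccc1)[C@H](C)[C@@H](O)[C@](O[Si](C)(C)C)(CO[Si](C(C)C)(C(C)C)C(C)C)CC#CC | intermediate
27 | 3-O-triethylsilyl ether of 26 | O=C(N1C(=O)OC[C@H]1Cc1ccccc1)[C@H](C)[C@@H](O[Si](CC)(CC)CC)[C@](O[Si](C)(C)C)(CO[Si](C(C)C)(C(C)C)C(C)C)CC#CC | intermediate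
28 | (2R,3R,4R)-2-methyl-3-(triethylsilyloxy)-4-[(triisopropylsilyloxy)methyl]-4-(trimethylsilyloxy)oct-6-ynoic acid | OC(=O)[C@H](C)[C@@H](O[Si](CC)(CC)CC)[C@](O[Si](C)(C)C)(CO[Si](C(C)C)(C(C)C)C(C)C)CC#CC | intermediate
29 | mixed anhydride of 28 with 2,4,6-trichlorobenzoic acid | O=C(OC(=O)[C@H](C)[C@@H](O[Si](CC)(CC)CC)[C@](O[Si](C)(C)C)(CO[Si](C(C)C)(C(C)C)C(C)C)CC#CC)c1c(Cl)cc(Cl)cc1Cl | intermediate (not isolated)
30 | seco ester: (3S,4Z,8S)-4,8-dimethyl-6-methylideneundec-4-en-9-yn-3-yl ester of acid 28 | CC#C[C@@H](C)CC(=C)/C=C(/C)[C@H](CC)OC(=O)[C@H](C)[C@@H](O[Si](CC)(CC)CC)[C@](O[Si](C)(C)C)(CO[Si](C(C)C)(C(C)C)C(C)C)CC#CC | intermediate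
31 | 14-membered cycloalkyne lactone, C6≡C7, C3 OSiEt3, C4 OSiMe3, C4′ OSi(iPr)3, 11Z, (2R,3R,4R,8S,13S) | C=C1/C=C(/C)[C@H](CC)OC(=O)[C@H](C)[C@@H](O[Si](CC)(CC)CC)[C@](O[Si](C)(C)C)(CO[Si](C(C)C)(C(C)C)C(C)C)CC#C[C@@H](C)C1 | intermediate
32 | cycloalkyne lactone 31 with free C4 hydroxyl | C=C1/C=C(/C)[C@H](CC)OC(=O)[C@H](C)[C@@H](O[Si](CC)(CC)CC)[C@](O)(CO[Si](C(C)C)(C(C)C)C(C)C)CC#C[C@@H](C)C1 | intermediate
33 | C4 dimethylsilyl ether of 32 | C=C1/C=C(/C)[C@H](CC)OC(=O)[C@H](C)[C@@H](O[Si](CC)(CC)CC)[C@](O[SiH](C)C)(CO[Si](C(C)C)(C(C)C)C(C)C)CC#C[C@@H](C)C1 | intermediate (not isolated)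
34 | oxasilolane-fused macrocycle, SiMe2 between O4 and C6, C6=C7 with C5 and C8 cis | C=C1/C=C(/C)[C@H](CC)OC(=O)[C@H](C)[C@@H](O[Si](CC)(CC)CC)[C@](O[Si]2(C)C)(CO[Si](C(C)C)(C(C)C)C(C)C)C/C2=C\[C@@H](C)C1 | intermediate
35 | C6 alkenyl iodide, C5 and C8 cis, free C4 hydroxyl, C3 OSiEt3, C4′ OSi(iPr)3 | C=C1/C=C(/C)[C@H](CC)OC(=O)[C@H](C)[C@@H](O[Si](CC)(CC)CC)[C@](O)(CO[Si](C(C)C)(C(C)C)C(C)C)C/C(I)=C\[C@@H](C)C1 | intermediate
36 | C6 alkenyl iodide with C3 and C4 OSiEt3, C4′ OSi(iPr)3 | C=C1/C=C(/C)[C@H](CC)OC(=O)[C@H](C)[C@@H](O[Si](CC)(CC)CC)[C@](O[Si](CC)(CC)CC)(CO[Si](C(C)C)(C(C)C)C(C)C)C/C(I)=C\[C@@H](C)C1 | intermediate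
37 | C6 methyl enol ether with C3 and C4 OSiEt3, C4′ OSi(iPr)3 | C=C1/C=C(/C)[C@H](CC)OC(=O)[C@H](C)[C@@H](O[Si](CC)(CC)CC)[C@](O[Si](CC)(CC)CC)(CO[Si](C(C)C)(C(C)C)C(C)C)C/C(OC)=C\[C@@H](C)C1 | intermediate
38 | C3 carbinol (3R) with C4 OSiEt3, C4′ OSi(iPr)3, C6 methyl enol ether | C=C1/C=C(/C)[C@H](CC)OC(=O)[C@H](C)[C@@H](O)[C@](O[Si](CC)(CC)CC)(CO[Si](C(C)C)(C(C)C)C(C)C)C/C(OC)=C\[C@@H](C)C1 | intermediate
39 | C3 ketone with C4 OSiEt3, C4′ OSi(iPr)3, C6 methyl enol ether | C=C1/C=C(/C)[C@H](CC)OC(=O)[C@H](C)C(=O)[C@](O[Si](CC)(CC)CC)(CO[Si](C(C)C)(C(C)C)C(C)C)C/C(OC)=C\[C@@H](C)C1 | intermediate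
40 | CNP0325854.3, (2R,4R,8S,13S) with 6-methoxy enol ether (C5 and C8 cis) and 11Z diene | C=C1/C=C(/C)[C@H](CC)OC(=O)[C@H](C)C(=O)[C@](O)(CO)C/C(OC)=C\[C@@H](C)C1 | target

**Step count and risks**

Total: 27 steps. Longest linear sequence: 19 steps (steps 1–6, 15–27).

Step 19 (ring-closing alkyne metathesis). What may go wrong: intermolecular metathesis (oligomer formation) outruns ring closure, or the catalyst decays before the two hindered alkynes (neopentylic on the C5 side, α-branched on the C8 side) are turned over. Fallback: close the ring at the ester and make C6≡C7 earlier by acetylide chemistry, setting out from epoxide 4 and terminal alkyne 15 and returning at cycloalkyne 31. The lithium acetylide of 15 (LiN(iPr)2, THF, −78 °C) with BF3·OEt2 should open 4 at its CH2 terminus to give the tertiary alcohol F1, in which C5–C6 is formed and C6≡C7 is already in place. Me3SiOTf/2,6-lutidine would give the C4 trimethylsilyl ether F2, and Swern oxidation of its primary TES ether the aldehyde F3. Evans syn-aldol with 9 would give the adduct F4 and Et3SiOTf its C3 triethylsilyl ether F5, as in steps 15 and 16. Miyaura borylation of the alkenyl bromide (B2pin2, PdCl2(PPh3)2, KOPh, toluene, 50 °C) would give the pinacol boronate F6, and Suzuki coupling with 21 (Pd(PPh3)4, K3PO4) the hydroxy imide F7. LiOH/H2O2 would give the seco hydroxy acid F8. Yamaguchi macrolactonisation of F8 under high dilution should then give 31.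

Step 22 (iododesilylation). What may go wrong: electrophilic iodination of the conjugated diene competes with ipso substitution at C6. Fallback: place the metal by hydrozirconation, whose carbon–zirconium bond reacts with iodine much faster than any alkene, setting out from cycloalkyne 31 and returning at iodide 35. Cp2Zr(H)Cl in THF should add syn across C6≡C7 with zirconium on C6, the carbon next to the CH2 rather than the branched CH substituent, to give the alkenylzirconocene chloride F9 (not isolated). I2 at 0 °C would give the C4 trimethylsilyl alkenyl iodide F10 with retention. Pyridinium p-toluenesulfonate in MeOH then removes the trimethylsilyl group to give 35. Regiocontrol here rests on sterics alone, so a minor C7 iodide would have to be separated.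

Step 24 (copper-catalysed methoxylation). What may go wrong: C–O coupling at the hindered, fully substituted C6–I carbon is slow, so that carbonate and methanol at 80 °C cause lactone methanolysis, β-elimination of the C3 silyloxy group or epimerisation at C2 first. Fallback: form the C–O bond oxidatively at room temperature, setting out from iodide 36 and returning at enol ether 37. Miyaura borylation (B2pin2, PdCl2(PPh3)2, KOPh, toluene, 50 °C) should give the C6 pinacol boronate F11 with retention. Copper-promoted Chan–Lam–Evans etherification (Cu(OAc)2, Et3N, MeOH, rt, air) should then give 37.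

**Further compounds**

F1 | step 19 | (2S,6S)-8-bromo-6-methyl-2-[(triethylsilyloxy)methyl]-1-(triisopropylsilyloxy)non-8-en-4-yn-2-ol | CC[Si](CC)(CC)OC[C@](O)(CO[Si](C(C)C)(C(C)C)C(C)C)CC#C[C@@H](C)CC(Br)=C
F2 | step 19 | 2-O-trimethylsilyl ether of F1 | CC[Si](CC)(CC)OC[C@](O[Si](C)(C)C)(CO[Si](C(C)C)(C(C)C)C(C)C)CC#C[C@@H](C)CC(Br)=C
F3 | step 19 | (2R,6S)-8-bromo-6-methyl-2-[(triisopropylsilyloxy)methyl]-2-(trimethylsilyloxy)non-8-en-4-ynal | O=C[C@](O[Si](C)(C)C)(CO[Si](C(C)C)(C(C)C)C(C)C)CC#C[C@@H](C)CC(Br)=C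
F4 | step 19 | Evans syn-aldol adduct of 9 and F3 (2R,3R,4R; free C3 hydroxyl) | O=C(N1C(=O)OC[C@H]1Cc1ccccc1)[C@H](C)[C@@H](O)[C@](O[Si](C)(C)C)(CO[Si](C(C)C)(C(C)C)C(C)C)CC#C[C@@H](C)CC(Br)=C
F5 | step 19 | 3-O-triethylsilyl ether of F4 | O=C(N1C(=O)OC[C@H]1Cc1ccccc1)[C@H](C)[C@@H](O[Si](CC)(CC)CC)[C@](O[Si](C)(C)C)(CO[Si](C(C)C)(C(C)C)C(C)C)CC#C[C@@H](C)CC(Br)=C
F6 | step 19 | C10 pinacol boronate from F5 | O=C(N1C(=O)OC[C@H]1Cc1ccccc1)[C@H](C)[C@@H](O[Si](CC)(CC)CC)[C@](O[Si](C)(C)C)(CO[Si](C(C)C)(C(C)C)C(C)C)CC#C[C@@H](C)CC(=C)B1OC(C)(C)C(C)(C)O1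
F7 | step 19 | hydroxy imide with complete C1–C13 chain (C13 hydroxyl free) | O=C(N1C(=O)OC[C@H]1Cc1ccccc1)[C@H](C)[C@@H](O[Si](CC)(CC)CC)[C@](O[Si](C)(C)C)(CO[Si](C(C)C)(C(C)C)C(C)C)CC#C[C@@H](C)CC(=C)/C=C(/C)[C@H](CC)O
F8 | step 19 | seco hydroxy acid (C1 acid; C13 hydroxyl; C6≡C7) | OC(=O)[C@H](C)[C@@H](O[Si](CC)(CC)CC)[C@](O[Si](C)(C)C)(CO[Si](C(C)C)(C(C)C)C(C)C)CC#C[C@@H](C)CC(=C)/C=C(/C)[C@H](CC)O
F9 | step 22 | C6 alkenylzirconocene chloride from 31 (C5 and C8 cis) | C=C1/C=C(/C)[C@H](CC)OC(=O)[C@H](C)[C@@H](O[Si](CC)(CC)CC)[C@](O[Si](C)(C)C)(CO[Si](C(C)C)(C(C)C)C(C)C)C/C([Zr](Cl)(C2C=CC=C2)C2C=CC=C2)=C\[C@@H](C)C1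
F10 | step 22 | C6 alkenyl iodide with C4 OSiMe3 (C5 and C8 cis) | C=C1/C=C(/C)[C@H](CC)OC(=O)[C@H](C)[C@@H](O[Si](CC)(CC)CC)[C@](O[Si](C)(C)C)(CO[Si](C(C)C)(C(C)C)C(C)C)C/C(I)=C\[C@@H](C)C1
F11 | step 24 | C6 pinacol boronate from 36 (C5 and C8 cis) | C=C1/C=C(/C)[C@H](CC)OC(=O)[C@H](C)[C@@H](O[Si](CC)(CC)CC)[C@](O[Si](CC)(CC)CC)(CO[Si](C(C)C)(C(C)C)C(C)C)C/C(B2OC(C)(C)C(C)(C)O2)=C\[C@@H](C)C1
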